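**Assumption:** the target SMILES has no stereocentre and the diaryl ether is not a stable chiral axis, so the compound is achiral and is made as that one species. Racemic naringenin is used because its C2 centre is erased in step 2.

## Retrosynthetic overview

1. Target 9 is two genkwanin units joined from O-4' of unit 1 to C-8 of unit 2; the last step removes two benzyl ethers from 8.
2. Key disconnection: the C8–O bond of 8, made by copper-catalysed O-arylation of free genkwanin 4 with the C8 iodide 7.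
3. 7 comes from 4 by double O-benzylation (6) and C8 iodination; the 5-O-benzyl group steers iodine to C8, the 4'-O-benzyl group stops self-coupling.
4. 4 comes from naringenin 1 by 7-O-methylation (2) and dehydrogenation.
5. Rings: none is built; rings A, B and C of both units come with naringenin, ring C is oxidised to the pyranone in step 2, and the two flavones are joined in step 5.

## Route

Step 1
Reactants: 1 naringenin (racemic 5,7-dihydroxy-2-(4-hydroxyphenyl)-2,3-dihydro-4H-chromen-4-one)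
Product: 2 sakuranetin (racemic 5-hydroxy-2-(4-hydroxyphenyl)-7-methoxy-2,3-dihydro-4H-chromen-4-one)
Conditions: MeI (1.1 equiv), K2CO3 (1.1 equiv), DMF, rt
Reagents that add atoms: iodomethane, CI
Why: Williamson ether synthesis in which one equivalent of base forms only the 7-phenoxide (para to the ketone, pKa about 7.5), since the 5-OH is hydrogen-bonded to C4=O and the 4'-OH is an ordinary phenol (pKa about 10); no new stereocentre.

Step 2
Reactants: 2 sakuranetin
Product: 4 genkwanin (5-hydroxy-2-(4-hydroxyphenyl)-7-methoxy-4H-chromen-4-one), via 3-iodosakuranetin 3 (not isolated)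
Conditions: I2 (10 mol%), DMSO, 130 °C
Reagents that add atoms: none
Why: Iodine-catalysed dehydrogenation of a flavanone (alpha-iodination of the ketone, loss of HI to the conjugated chromone, DMSO re-oxidises HI to I2); the C2 stereocentre is removed.

Step 3
Reactants: 4 genkwanin
Product: 6 5-(benzyloxy)-2-[4-(benzyloxy)phenyl]-7-methoxy-4H-chromen-4-one, via 4'-O-benzylgenkwanin 5 (not isolated)
Conditions: BnBr (3 equiv), K2CO3 (4 equiv), n-Bu4NI (10 mol%), DMF, 70 °C
Reagents that add atoms: benzyl bromide, BrCc1ccccc1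
Why: Double Williamson etherification in which the 4'-OH reacts first (5) and the chelated 5-OH follows under heat, excess bromide and iodide catalysis; no stereocentre.

Step 4
Reactants: 6 5-(benzyloxy)-2-[4-(benzyloxy)phenyl]-7-methoxy-4H-chromen-4-one
Product: 7 5-(benzyloxy)-2-[4-(benzyloxy)phenyl]-8-iodo-7-methoxy-4H-chromen-4-one
Conditions: NIS (1.1 equiv), TFA (0.3 equiv), MeCN–CH2Cl2, 0 °C to rt, dark
Reagents that add atoms: N-iodosuccinimide, O=C1CCC(=O)N1I
Why: Electrophilic aromatic iodination, which for 5,7-dialkoxyflavones goes to C8 (ortho to 7-OMe and O-1, para to 5-OBn), while ring B and the benzyl rings are far less activated; no stereocentre.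

Step 5
Reactants: 7 5-(benzyloxy)-2-[4-(benzyloxy)phenyl]-8-iodo-7-methoxy-4H-chromen-4-one; 4 genkwanin (1.5 equiv, excess recovered)
Product: 8 5-(benzyloxy)-2-[4-(benzyloxy)phenyl]-8-[4-(5-hydroxy-7-methoxy-4-oxo-4H-chromen-2-yl)phenoxy]-7-methoxy-4H-chromen-4-one
Conditions: CuI (20 mol%), 2,2,6,6-tetramethylheptane-3,5-dione (40 mol%), Cs2CO3 (2 equiv), NMP, 110 °C, argon
Reagents that add atoms: none
Why: Proposed new method: a copper-catalysed Ullmann-type O-arylation of the 4'-phenoxide of a flavone that keeps its chelated 5-hydroxyl free, using a flavone C8 iodide flanked by the pyran oxygen and a methoxy group, a pairing not yet shown; the diketonate-ligated monovalent copper phenoxide adds oxidatively to the C8–I bond (8-iodoflavones are known to insert copper in classical Ullmann biaryl couplings) and the trivalent copper aryl aryloxide gives the ether by C–O reductive elimination, while the 5-OH of 4 stays out because it is hydrogen-bonded, peri-hindered and, if deprotonated, only forms a keto-phenolate chelate of the same O,O ligand class as the diketone and so should not poison the catalyst; the closest known reaction type is the ligand-accelerated Ullmann diaryl ether synthesis of ortho-substituted aryl iodides with phenols; no stereocentre is formed.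

Step 6
Reactants: 8 5-(benzyloxy)-2-[4-(benzyloxy)phenyl]-8-[4-(5-hydroxy-7-methoxy-4-oxo-4H-chromen-2-yl)phenoxy]-7-methoxy-4H-chromen-4-one
Product: 9 5-hydroxy-8-[4-(5-hydroxy-7-methoxy-4-oxo-4H-chromen-2-yl)phenoxy]-2-(4-hydroxyphenyl)-7-methoxy-4H-chromen-4-one (target)
Conditions: H2 (1 atm), 10% Pd/C, THF–MeOH, rt
Reagents that add atoms: none
Why: Catalytic hydrogenolysis of the two aryl benzyl ethers, under which the methyl ethers, the diaryl ether and the conjugated chromone C2=C3 bonds are inert at 1 atm and rt; the product is achiral, so nothing can be scrambled.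

## Compound list

1 | naringenin, racemic 5,7-dihydroxy-2-(4-hydroxyphenyl)-2,3-dihydro-4H-chromen-4-one | O=C1CC(c2ccc(O)cc2)Oc2cc(O)cc(O)c12 | starting material
2 | sakuranetin, racemic 5-hydroxy-2-(4-hydroxyphenyl)-7-methoxy-2,3-dihydro-4H-chromen-4-one | COc1cc(O)c2C(=O)CC(c3ccc(O)cc3)Oc2c1 | intermediate
3 | 3-iodosakuranetin, 5-hydroxy-2-(4-hydroxyphenyl)-3-iodo-7-methoxy-2,3-dihydro-4H-chromen-4-one (racemic diastereomer mixture, not isolated) | COc1cc(O)c2C(=O)C(I)C(c3ccc(O)cc3)Oc2c1 | intermediate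
4 | genkwanin, 5-hydroxy-2-(4-hydroxyphenyl)-7-methoxy-4H-chromen-4-one | COc1cc(O)c2c(=O)cc(-c3ccc(O)cc3)oc2c1 | intermediate
5 | 4'-O-benzylgenkwanin, 2-[4-(benzyloxy)phenyl]-5-hydroxy-7-methoxy-4H-chromen-4-one (not isolated) | COc1cc(O)c2c(=O)cc(-c3ccc(OCc4ccccc4)cc3)oc2c1 | intermediate
6 | 5-(benzyloxy)-2-[4-(benzyloxy)phenyl]-7-methoxy-4H-chromen-4-one | COc1cc(OCc2ccccc2)c2c(=O)cc(-c3ccc(OCc4ccccc4)cc3)oc2c1 | intermediate
7 | 5-(benzyloxy)-2-[4-(benzyloxy)phenyl]-8-iodo-7-methoxy-4H-chromen-4-one | COc1cc(OCc2ccccc2)c2c(=O)cc(-c3ccc(OCc4ccccc4)cc3)oc2c1I | intermediate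
8 | 5-(benzyloxy)-2-[4-(benzyloxy)phenyl]-8-[4-(5-hydroxy-7-methoxy-4-oxo-4H-chromen-2-yl)phenoxy]-7-methoxy-4H-chromen-4-one | COc1cc(O)c2c(=O)cc(-c3ccc(Oc4c(OC)cc(OCc5ccccc5)c5c(=O)cc(-c6ccc(OCc7ccccc7)cc6)oc45)cc3)oc2c1 | intermediate
9 | 5-hydroxy-8-[4-(5-hydroxy-7-methoxy-4-oxo-4H-chromen-2-yl)phenoxy]-2-(4-hydroxyphenyl)-7-methoxy-4H-chromen-4-one (achiral) | COc1cc(O)c2c(=O)cc(-c3ccc(Oc4c(OC)cc(O)c5c(=O)cc(-c6ccc(O)cc6)oc45)cc3)oc2c1 | target

## Step count and risks

Total steps: 6. Longest linear sequence: 6 (1 → 2 → 4 → 6 → 7 → 8 → 9); compound 4 is used twice, in steps 3 and 5.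

**Step 5 (the proposed new coupling).** The iodide is doubly ortho-substituted and electron-rich and the 4'-phenoxide is a weak nucleophile, so the reaction may stall or give hydrodeiodination or the 8,8''-biflavone. The fallback uses known chemistry and reverses the polarity, so that the C8 oxygen is the nucleophile and the ring B carbon is a para-activated fluoride. It sets out from 7 and comes back at 8. Miyaura borylation of 7 (bis(pinacolato)diboron, PdCl2(dppf), KOAc, dioxane, 90 °C) gives the pinacol boronate F1. Oxidation with NaBO3·4H2O in THF–water gives the 8-hydroxyflavone F2. SNAr with 4-fluorobenzaldehyde (K2CO3, DMF, 120 °C) gives the aldehyde F3. Claisen–Schmidt condensation with commercial 2',6'-dihydroxy-4'-methoxyacetophenone (KOH, EtOH, rt) gives the chalcone F4. Oxidative cyclisation (I2 cat., DMSO, 130 °C) closes ring C of unit 1; the two ortho hydroxyls are equivalent, so only 8 can form.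

**Step 4 (regiochemistry of iodination).** Iodine could enter at C6 or C3', or twice. The fallback fixes C8 by the para selectivity of the Elbs oxidation of a free 5-hydroxyflavone. It sets out from 5 (isolated on purpose by running step 3 with 1.05 equiv BnBr at rt) and comes back at 9. Treating 5 with K2S2O8 in aqueous KOH–pyridine at 0–20 °C gives the potassium 8-sulfate F5, which hot aqueous HCl hydrolyses to the 5,8-dihydroxyflavone F6. SNAr with 4-fluorobenzaldehyde (K2CO3, DMF, 100 °C, argon) at the only non-chelated hydroxyl gives the aldehyde F7. Condensation with 2',6'-dihydroxy-4'-methoxyacetophenone (KOH, EtOH) gives the chalcone F8. Cyclisation with I2 (cat.) in DMSO gives the mono-benzyl biflavone F9, and hydrogenolysis (H2, 10% Pd/C) gives 9.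

**Step 1 (mono-methylation).** Over-methylation at O-4' or base-induced opening to the chalcone may lower the yield. The fallback differentiates the hydroxyls by acyl protection. It sets out from 1 and comes back at 2. Ac2O in pyridine gives the triacetate F10. PhSH with catalytic imidazole in NMP at 0 °C removes only the most labile 7-O-acetyl to give the 7-hydroxy diacetate F11. Mitsunobu methylation (MeOH, PPh3, DIAD, THF) gives the 7-O-methyl diacetate F12, and HCl in MeOH at 50 °C gives 2.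

## Further compounds

F1 | step 5 | 5-(benzyloxy)-2-[4-(benzyloxy)phenyl]-7-methoxy-8-(4,4,5,5-tetramethyl-1,3,2-dioxaborolan-2-yl)-4H-chromen-4-one | COc1cc(OCc2ccccc2)c2c(=O)cc(-c3ccc(OCc4ccccc4)cc3)oc2c1B1OC(C)(C)C(C)(C)O1
F2 | step 5 | 5-(benzyloxy)-2-[4-(benzyloxy)phenyl]-8-hydroxy-7-methoxy-4H-chromen-4-one | COc1cc(OCc2ccccc2)c2c(=O)cc(-c3ccc(OCc4ccccc4)cc3)oc2c1O
F3 | step 5 | 4-({5-(benzyloxy)-2-[4-(benzyloxy)phenyl]-7-methoxy-4-oxo-4H-chromen-8-yl}oxy)benzaldehyde | COc1cc(OCc2ccccc2)c2c(=O)cc(-c3ccc(OCc4ccccc4)cc3)oc2c1Oc1ccc(C=O)cc1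
F4 | step 5 | (E)-3-[4-({5-(benzyloxy)-2-[4-(benzyloxy)phenyl]-7-methoxy-4-oxo-4H-chromen-8-yl}oxy)phenyl]-1-(2,6-dihydroxy-4-methoxyphenyl)prop-2-en-1-one | COc1cc(O)c(C(=O)/C=C/c2ccc(Oc3c(OC)cc(OCc4ccccc4)c4c(=O)cc(-c5ccc(OCc6ccccc6)cc5)oc34)cc2)c(O)c1
F5 | step 4 | potassium 2-[4-(benzyloxy)phenyl]-5-hydroxy-7-methoxy-4-oxo-4H-chromen-8-yl sulfate | COc1cc(O)c2c(=O)cc(-c3ccc(OCc4ccccc4)cc3)oc2c1OS(=O)(=O)[O-].[K+]
F6 | step 4 | 2-[4-(benzyloxy)phenyl]-5,8-dihydroxy-7-methoxy-4H-chromen-4-one | COc1cc(O)c2c(=O)cc(-c3ccc(OCc4ccccc4)cc3)oc2c1O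
F7 | step 4 | 4-({2-[4-(benzyloxy)phenyl]-5-hydroxy-7-methoxy-4-oxo-4H-chromen-8-yl}oxy)benzaldehyde | COc1cc(O)c2c(=O)cc(-c3ccc(OCc4ccccc4)cc3)oc2c1Oc1ccc(C=O)cc1
F8 | step 4 | (E)-3-[4-({2-[4-(benzyloxy)phenyl]-5-hydroxy-7-methoxy-4-oxo-4H-chromen-8-yl}oxy)phenyl]-1-(2,6-dihydroxy-4-methoxyphenyl)prop-2-en-1-one | COc1cc(O)c(C(=O)/C=C/c2ccc(Oc3c(OC)cc(O)c4c(=O)cc(-c5ccc(OCc6ccccc6)cc5)oc34)cc2)c(O)c1
F9 | step 4 | 2-[4-(benzyloxy)phenyl]-5-hydroxy-8-[4-(5-hydroxy-7-methoxy-4-oxo-4H-chromen-2-yl)phenoxy]-7-methoxy-4H-chromen-4-one | COc1cc(O)c2c(=O)cc(-c3ccc(Oc4c(OC)cc(O)c5c(=O)cc(-c6ccc(OCc7ccccc7)cc6)oc45)cc3)oc2c1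
F10 | step 1 | racemic naringenin triacetate, 2-(4-acetoxyphenyl)-4-oxo-3,4-dihydro-2H-chromene-5,7-diyl diacetate | CC(=O)Oc1ccc(cc1)C1CC(=O)c2c(OC(C)=O)cc(OC(C)=O)cc2O1
F11 | step 1 | racemic 5,4'-di-O-acetylnaringenin, 2-(4-acetoxyphenyl)-7-hydroxy-4-oxo-3,4-dihydro-2H-chromen-5-yl acetate | CC(=O)Oc1ccc(cc1)C1CC(=O)c2c(OC(C)=O)cc(O)cc2O1
F12 | step 1 | racemic 5,4'-di-O-acetylsakuranetin, 2-(4-acetoxyphenyl)-7-methoxy-4-oxo-3,4-dihydro-2H-chromen-5-yl acetate | COc1cc(OC(C)=O)c2C(=O)CC(c3ccc(OC(C)=O)cc3)Oc2c1
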